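**Retrosynthetic overview**
1. Endgame: the C2 ketone comes from a C2 carbinol. The ten-membered carbocycle (C1–C10) is closed last, at C1–C2, by intramolecular allylchromium addition in a bromo aldehyde that already carries the lactone.
2. Key disconnection: the O–C12(=O) unit of the five-membered lactone ring (O, C12, C11, C7, C6) is removed as CO2. This leaves an open chain with an alkenyl boronate at C11 and an allylic acetate at C6.
3. Enabling feature: C6 is the allylic terminus of the C4=C5 double bond and stands 1,3 to the sp2 carbon C11 across C7. The O–C(=O) unit of CO2 therefore bridges C6 and C11 as a five-membered ring, and of the two secondary acetates (C6, C8) only the one at C6 can ionise.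
4. The C4=C5 geometry and C15 come from the C6 propargylic alcohol (trans-hydroalumination/iodination, then hydroxymethylation). C6 and C7 are set by an Evans syn aldol, and C8 by 1,3-syn reduction of a Weinreb-derived ketone.
5. Ring order: lactone ring (step 15), then ten-membered carbocycle (step 20).

Key step: step 15

Remark: germacrane numbering is used throughout (ring C1–C10 with C2 ketone, C4=C5, C6 lactone carbinol, C7, C8 acetoxy carbon, C10 bearing =C14H2; C11 bearing =C13H2; C12 lactone carbonyl; C15 acetoxymethyl carbon); 36 is taken on as a mixture of C2 epimers because step 21 erases that centre.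

Step 1
Reactants: 1 4-(tert-butyldimethylsilyloxy)but-1-yne
Product: 3 5-(tert-butyldimethylsilyloxy)pent-2-ynal, via lithium acetylide 2 (not isolated)
Conditions: n-BuLi, THF, −78 °C; DMF, −78 → 0 °C; inverse quench into cold aqueous phosphate buffer
Reagents that add atoms: N,N-dimethylformamide, CN(C)C=O
Why: Formylation of a lithium acetylide with DMF, in which the hemiaminal alkoxide collapses only on the buffered quench, so the ynal never meets free amine base.

Step 2
Reactants: 4 3-bromobut-3-en-1-ol
Product: 5 3-bromobut-3-enoic acid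
Conditions: TEMPO (cat.), PhI(OAc)2, MeCN/H2O, rt
Reagents that add atoms: water, O
Why: TEMPO/PhI(OAc)2 oxidation of a primary alcohol through the aldehyde hydrate runs without base, so the 1-bromovinyl double bond should stay out of conjugation.

Step 3
Reactants: 5 3-bromobut-3-enoic acid; 6 (S)-4-benzyloxazolidin-2-one
Product: 9 (S)-4-benzyl-3-(3-bromobut-3-enoyl)oxazolidin-2-one, via mixed pivalic anhydride 7 (not isolated), via lithiated oxazolidinone 8 (not isolated)
Conditions: 5, t-BuCOCl, Et3N, THF, −78 → 0 °C; separately 6, n-BuLi, THF, −78 °C; combine at −78 °C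
Reagents that add atoms: none
Why: Mixed-anhydride N-acylation of a lithiated oxazolidinone at low temperature, with attack at the less hindered carbonyl of 7 and no change at the stereocentre of 6.

Step 4
Reactants: 9 (S)-4-benzyl-3-(3-bromobut-3-enoyl)oxazolidin-2-one; 3 5-(tert-butyldimethylsilyloxy)pent-2-ynal
Product: 11 (S)-4-benzyl-3-[(2S,3S)-2-(1-bromovinyl)-7-(tert-butyldimethylsilyloxy)-3-hydroxyhept-4-ynoyl]oxazolidin-2-one, via boron dienolate 10 (not isolated)
Conditions: Bu2BOTf, Et3N, CH2Cl2, −78 → 0 °C; 3, −78 → 0 °C; pH 7 buffer, MeOH, H2O2, 0 °C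
Reagents that add atoms: none
Why: Evans syn aldol, in which the Z-dibutylboron dienolate reacts at its α-carbon through a Zimmerman–Traxler chair on the face away from the benzyl group, which should set C7 and C6 together (O6 syn to C11 in the C5–C9 zigzag).

Step 5
Reactants: 11 aldol adduct
Product: 12 (2S,3S)-2-(1-bromovinyl)-7-(tert-butyldimethylsilyloxy)-3-hydroxy-N-methoxy-N-methylhept-4-ynamide
Conditions: MeNH(OMe)·HCl, AlMe3, CH2Cl2/THF, −20 → 0 °C
Reagents that add atoms: N,O-dimethylhydroxylamine hydrochloride, CNOC.Cl
Why: Aluminium-amide transamidation (Weinreb amide synthesis), assisted by the free β-hydroxyl, cleaves the exocyclic imide carbonyl without touching C6 or C7.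

Step 6
Reactants: 13 2-methylenepropane-1,3-diol
Product: 14 2-[(tert-butyldimethylsilyloxy)methyl]prop-2-en-1-ol
Conditions: NaH (1 equiv), THF, rt; t-BuMe2SiCl
Reagents that add atoms: tert-butyldimethylsilyl chloride, CC(C)(C)[Si](C)(C)Cl
Why: Monosilylation of a symmetrical diol through its sparingly soluble monosodium alkoxide.

Step 7
Reactants: 14 2-[(tert-butyldimethylsilyloxy)methyl]prop-2-en-1-ol
Product: 15 tert-butyl{[2-(chloromethyl)prop-2-en-1-yl]oxy}dimethylsilane
Conditions: NCS, Me2S, CH2Cl2, −20 → 0 °C
Reagents that add atoms: N-chlorosuccinimide, O=C1CCC(=O)N1Cl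
Why: Corey–Kim-type chlorination, in which the alkoxysulfonium salt of an allylic alcohol is displaced by chloride under neutral conditions that spare the silyl ether.

Step 8
Reactants: 15 allylic chloride; 12 Weinreb amide
Product: 17 open-chain C8 ketone (C6 hydroxyl and C7 as in 11; C9–C10(=C14H2)–C1H2OTBS arm attached), via allylic Grignard reagent 16 (not isolated)
Conditions: 15, Mg, THF, 0 °C; then 12 (one third of an equivalent), −78 → −30 °C; cold pH 7 buffer
Reagents that add atoms: none
Why: Weinreb ketone synthesis, in which the allylic Grignard reagent (degenerate in its two CH2 termini) adds only once because the chelated tetrahedral intermediate survives until the cold buffered quench, which should keep both β,γ-double bonds and C7 in place.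

Step 9
Reactants: 17 C8 ketone
Product: 19 alkynyl syn-1,3-diol (all-syn C6–O/C7–C11/C8–O triad), via diethylboron chelate 18 (not isolated)
Conditions: Et2BOMe, THF/MeOH, −78 °C; NaBH4, −78 °C; repeated co-evaporation with MeOH
Reagents that add atoms: none
Why: Narasaka–Prasad reduction, in which external hydride attacks the six-membered boron chelate axially on the face opposite the pseudo-axial C7 substituent, which should give the 1,3-syn diol and so set C8.

Step 10
Reactants: 19 alkynyl syn-1,3-diol
Product: 21 (Z)-C4 alkenyl iodide diol (iodine cis to C6), via cyclic alkenylaluminate 20 (not isolated)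
Conditions: NaAlH2(OCH2CH2OMe)2, THF, 0 °C → rt; I2, −78 °C
Reagents that add atoms: iodine, II
Why: Hydroxyl-directed trans-hydroalumination of the propargylic alcohol places aluminium on C4 inside a five-membered aluminate (cis to C6), and iodinolysis with retention fixes the C4=C5 geometry of the target.

Step 11
Reactants: 21 alkenyl iodide diol
Product: 23 triol with C15 hydroxymethyl group cis to C6, via C4 alkenyllithium 22 (not isolated)
Conditions: MeLi (2 equiv), Et2O, −78 °C; t-BuLi (2 equiv), −78 °C; CH2O (gas from cracked paraformaldehyde), −78 → −20 °C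
Reagents that add atoms: formaldehyde, C=O
Why: Iodine–lithium exchange outruns bromine–lithium exchange, the alkoxide-chelated alkenyllithium is configurationally stable at −78 °C, and it adds to formaldehyde with retention, which avoids any alkenylpalladium that could close onto a neighbouring olefin.

Step 12
Reactants: 23 triol
Product: 24 C15 triethylsilyl ether diol
Conditions: Et3SiCl, imidazole, CH2Cl2, −40 °C
Reagents that add atoms: chlorotriethylsilane, CC[Si](Cl)(CC)CC
Why: Chemoselective silylation of the only primary hydroxyl at low temperature, which turns O15 into a non-leaving group for step 15.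

Step 13
Reactants: 24 C15 triethylsilyl ether diol
Product: 26 C11 alkenyl pinacol boronate diol, via C11 alkenyllithium 25 (not isolated)
Conditions: MeLi (2 equiv), THF, −78 °C; t-BuLi (2 equiv), −78 °C; i-PrOBpin, −78 °C → rt; aq. NH4Cl
Reagents that add atoms: 2-isopropoxy-4,4,5,5-tetramethyl-1,3,2-dioxaborolane, CC(C)OB1OC(C)(C)C(C)(C)O1
Why: Bromine–lithium exchange followed by borylation reverses the polarity of C11 while no carbonyl group is present, and C7 is not affected.

Step 14
Reactants: 26 alkenyl boronate diol
Product: 27 alkenyl boronate C6,C8-diacetate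
Conditions: Ac2O, pyridine, DMAP (cat.), CH2Cl2, rt
Reagents that add atoms: acetic anhydride, CC(=O)OC(C)=O
Why: DMAP-catalysed acetylation of both secondary hydroxyls, where the C8 acetate is that of the target and the C6 acetate is the leaving group of step 15.

Step 15
Reactants: 27 alkenyl boronate C6,C8-diacetate
Product: 29 open-chain trans-α-methylene-γ-butyrolactone (C8 acetate; C15 triethylsilyl ether; C1 and C2 tert-butyldimethylsilyl ethers), via potassium acrylate 28 (not isolated)
Conditions: Cu(IPr)Cl (5 mol %; IPr = 1,3-bis(2,6-diisopropylphenyl)imidazol-2-ylidene), KOt-Bu (1.1 equiv, slow addition), CO2 (1 atm), THF, 60 °C; then Pd(PPh3)4 (5 mol %) into the same flask, 45 °C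
Reagents that add atoms: carbon dioxide, O=C=O
Why: Proposed new method: Cu(IPr)(Ot-Bu), formed from Cu(IPr)Cl and KOt-Bu, takes the alkenyl group from boron, CO2 inserts into the copper–C11 bond (C11–C12 formed) and KOt-Bu releases potassium acrylate 28, after which zerovalent palladium ionises with inversion the only allylic acetate (C6) to the C4–C5–C6 π-allyl complex and the tethered carboxylate oxygen attacks C6 anti to palladium (O–C6 formed), so that CO2 ends up stitched between C11 and C6. The closest known reaction types are the NHC–copper-catalysed carboxylation of alkenylboronic esters with CO2, the palladium-catalysed intramolecular allylic acyloxylation of allylic acetates, and the copper-catalysed three-component coupling of terminal alkynes, CO2 and allylic chlorides to allyl alkynoates, and only their merger on one substrate in one flask is new. The lactone ring closes in the 5-exo mode at the secondary allyl terminus C6, since attack at the fully substituted terminus C4 would need a seven-membered ring. C6 is controlled by double inversion, that is net retention of the aldol-derived configuration, which places C5 and C8 trans on the lactone, while C7 and C8 are untouched. The step needs C6–OAc to leave while C8–OAc stays (secured because only C6 is allylic), the C4=C5 geometry to hold (secured because syn/anti exchange would need a σ-bond from palladium to the fully substituted C4 and because O15 is a silyl ether and not a leaving group), and the alkenylcopper to choose CO2 over the esters (secured by the low carbonyl reactivity of NHC-bound alkenylcopper under 1 atm of CO2). It is run on the open chain because in the E-configured ten-membered ring the olefin face anti to the C6–O bond is the blocked inner face.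

Step 16
Reactants: 29 lactone with C15 triethylsilyl ether
Product: 31 lactone C8,C15-diacetate (C1 and C2 still tert-butyldimethylsilyl ethers), via C15 alcohol 30 (not isolated)
Conditions: PPTS (cat.), MeOH/CH2Cl2, 0 °C; evaporation; Ac2O, pyridine, DMAP (cat.), 0 °C
Reagents that add atoms: acetic anhydride, CC(=O)OC(C)=O
Why: Acid-catalysed methanolysis removes the primary triethylsilyl ether faster than the two primary tert-butyldimethylsilyl ethers, and acetylation of the crude alcohol installs the C15 acetate once no palladium step remains.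

Step 17
Reactants: 31 lactone C8,C15-diacetate
Product: 32 C1,C2-diol
Conditions: HF·pyridine, pyridine, THF, 0 °C → rt
Reagents that add atoms: none
Why: Buffered fluoride desilylation, which the acetates and the α-methylene lactone tolerate.

Step 18
Reactants: 32 C1,C2-diol
Product: 33 C1 allylic bromide with free C2 hydroxyl
Conditions: NBS, Me2S, CH2Cl2, −20 → 0 °C
Reagents that add atoms: N-bromosuccinimide, O=C1CCC(=O)N1Br
Why: Corey–Kim-type bromination is selective for the allylic hydroxyl, because only its alkoxysulfonium salt is displaced by bromide while that of the C2 hydroxyl reverts to the alcohol on work-up.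

Step 19
Reactants: 33 C1 allylic bromide
Product: 34 bromo aldehyde (C2 aldehyde)
Conditions: Dess–Martin periodinane, pyridine, CH2Cl2, 0 °C
Reagents that add atoms: none
Why: Dess–Martin oxidation under buffered, non-basic conditions should give the β,γ-unsaturated aldehyde without migration of the C4=C5 bond.

Step 20
Reactants: 34 bromo aldehyde
Product: 36 ten-membered C2 carbinol (mixture of C2 epimers), via allylchromium species 35 (not isolated)
Conditions: CrCl2 (8 equiv), THF, rt, 34 added by syringe pump (final 0.002 M)
Reagents that add atoms: none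
Why: Intramolecular Nozaki–Hiyama allylation, in which divalent chromium reduces only the allylic bromide and the allylchromium adds to the aldehyde through its γ-carbon, which in this 2-substituted allyl unit regenerates the exocyclic methylene and closes the ten-membered ring, while the new C2 centre needs no control.

Step 21
Reactants: 36 ten-membered C2 carbinol
Product: 37 target CNP0183179.1
Conditions: Dess–Martin periodinane, pyridine, CH2Cl2, 0 °C
Reagents that add atoms: none
Why: Buffered Dess–Martin oxidation erases the C2 centre and should give the doubly β,γ-unsaturated ketone without conjugation, and C6, C7 and C8 are not affected.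

**Compound list**
1 | 4-(tert-butyldimethylsilyloxy)but-1-yne | C#CCCO[Si](C)(C)C(C)(C)C | starting material
2 | lithium acetylide of 1 | [Li]C#CCCO[Si](C)(C)C(C)(C)C | intermediate
3 | 5-(tert-butyldimethylsilyloxy)pent-2-ynal | O=CC#CCCO[Si](C)(C)C(C)(C)C | intermediate
4 | 3-bromobut-3-en-1-ol | C=C(Br)CCO | starting material
5 | 3-bromobut-3-enoic acid | C=C(Br)CC(=O)O | intermediate
6 | (S)-4-benzyloxazolidin-2-one | O=C1N[C@@H](Cc2ccccc2)CO1 | starting material
7 | 3-bromobut-3-enoic pivalic anhydride | C=C(Br)CC(=O)OC(=O)C(C)(C)C | intermediate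
8 | N-lithio-(S)-4-benzyloxazolidin-2-one | O=C1N([Li])[C@@H](Cc2ccccc2)CO1 | intermediate
9 | (S)-4-benzyl-3-(3-bromobut-3-enoyl)oxazolidin-2-one | C=C(Br)CC(=O)N1[C@@H](Cc2ccccc2)COC1=O | intermediate
10 | (Z)-dibutylboron dienolate of 9 | C=C(Br)/C=C(\OB(CCCC)CCCC)N1[C@@H](Cc2ccccc2)COC1=O | intermediate
11 | syn aldol adduct (2S,3S in the acyl chain) | CC(C)(C)[Si](C)(C)OCCC#C[C@@H](O)[C@H](C(Br)=C)C(=O)N1[C@@H](Cc2ccccc2)COC1=O | intermediate
12 | Weinreb amide (2S,3S) | CC(C)(C)[Si](C)(C)OCCC#C[C@@H](O)[C@H](C(Br)=C)C(=O)N(C)OC | intermediate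
13 | 2-methylenepropane-1,3-diol | C=C(CO)CO | starting material
14 | 2-[(tert-butyldimethylsilyloxy)methyl]prop-2-en-1-ol | C=C(CO)CO[Si](C)(C)C(C)(C)C | intermediate
15 | tert-butyl{[2-(chloromethyl)prop-2-en-1-yl]oxy}dimethylsilane | C=C(CCl)CO[Si](C)(C)C(C)(C)C | intermediate
16 | 2-[(tert-butyldimethylsilyloxy)methyl]allylmagnesium chloride | C=C(C[Mg]Cl)CO[Si](C)(C)C(C)(C)C | intermediate
17 | open-chain C8 ketone, C6 hydroxyl and C7 as in 11 | CC(C)(C)[Si](C)(C)OCCC#C[C@@H](O)[C@H](C(Br)=C)C(=O)CC(=C)CO[Si](C)(C)C(C)(C)C | intermediate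
18 | O6-diethylboron chelate of 17 (dative bond to the ketone not drawn) | CC(C)(C)[Si](C)(C)OCCC#C[C@@H](OB(CC)CC)[C@H](C(Br)=C)C(=O)CC(=C)CO[Si](C)(C)C(C)(C)C | intermediate
19 | alkynyl syn-1,3-diol, all-syn C6/C7/C8 triad | CC(C)(C)[Si](C)(C)OCCC#C[C@@H](O)[C@H](C(Br)=C)[C@@H](O)CC(=C)CO[Si](C)(C)C(C)(C)C | intermediate
20 | sodium cyclic alkenylaluminate (O6–Al–C4 ring; O8 drawn protonated) | CC(C)(C)[Si](C)(C)OCCC1=C[C@H]([C@H](C(Br)=C)[C@@H](O)CC(=C)CO[Si](C)(C)C(C)(C)C)O[Al-]1(OCCOC)OCCOC.[Na+] | intermediate
21 | (Z)-C4 alkenyl iodide diol | CC(C)(C)[Si](C)(C)OCC/C(I)=C/[C@@H](O)[C@H](C(Br)=C)[C@@H](O)CC(=C)CO[Si](C)(C)C(C)(C)C | intermediate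
22 | C4 alkenyllithium bis(lithium alkoxide) | CC(C)(C)[Si](C)(C)OCC/C([Li])=C/[C@@H](O[Li])[C@H](C(Br)=C)[C@@H](O[Li])CC(=C)CO[Si](C)(C)C(C)(C)C | intermediate
23 | triol, C15 hydroxymethyl cis to C6 | CC(C)(C)[Si](C)(C)OCC/C(CO)=C/[C@@H](O)[C@H](C(Br)=C)[C@@H](O)CC(=C)CO[Si](C)(C)C(C)(C)C | intermediate
24 | C15 triethylsilyl ether diol | CC(C)(C)[Si](C)(C)OCC/C(CO[Si](CC)(CC)CC)=C/[C@@H](O)[C@H](C(Br)=C)[C@@H](O)CC(=C)CO[Si](C)(C)C(C)(C)C | intermediate
25 | C11 alkenyllithium bis(lithium alkoxide) | CC(C)(C)[Si](C)(C)OCC/C(CO[Si](CC)(CC)CC)=C/[C@@H](O[Li])[C@H](C([Li])=C)[C@@H](O[Li])CC(=C)CO[Si](C)(C)C(C)(C)C | intermediate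
26 | C11 alkenyl pinacol boronate diol | CC(C)(C)[Si](C)(C)OCC/C(CO[Si](CC)(CC)CC)=C/[C@@H](O)[C@H](C(=C)B1OC(C)(C)C(C)(C)O1)[C@@H](O)CC(=C)CO[Si](C)(C)C(C)(C)C | intermediate
27 | C11 alkenyl pinacol boronate C6,C8-diacetate | CC(C)(C)[Si](C)(C)OCC/C(CO[Si](CC)(CC)CC)=C/[C@@H](OC(C)=O)[C@H](C(=C)B1OC(C)(C)C(C)(C)O1)[C@@H](OC(C)=O)CC(=C)CO[Si](C)(C)C(C)(C)C | intermediate
28 | potassium 2-substituted acrylate (C12 carboxylate) diacetate | CC(C)(C)[Si](C)(C)OCC/C(CO[Si](CC)(CC)CC)=C/[C@@H](OC(C)=O)[C@H](C(=C)C(=O)[O-])[C@@H](OC(C)=O)CC(=C)CO[Si](C)(C)C(C)(C)C.[K+] | intermediate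
29 | open-chain trans-α-methylene-γ-butyrolactone, C15 triethylsilyl ether | CC(C)(C)[Si](C)(C)OCC/C(CO[Si](CC)(CC)CC)=C/[C@H]1OC(=O)C(=C)[C@@H]1[C@@H](OC(C)=O)CC(=C)CO[Si](C)(C)C(C)(C)C | intermediate
30 | lactone C15 alcohol | CC(C)(C)[Si](C)(C)OCC/C(CO)=C/[C@H]1OC(=O)C(=C)[C@@H]1[C@@H](OC(C)=O)CC(=C)CO[Si](C)(C)C(C)(C)C | intermediate
31 | lactone C8,C15-diacetate | CC(C)(C)[Si](C)(C)OCC/C(COC(C)=O)=C/[C@H]1OC(=O)C(=C)[C@@H]1[C@@H](OC(C)=O)CC(=C)CO[Si](C)(C)C(C)(C)C | intermediate
32 | C1,C2-diol | OCC/C(COC(C)=O)=C/[C@H]1OC(=O)C(=C)[C@@H]1[C@@H](OC(C)=O)CC(=C)CO | intermediate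
33 | C1 allylic bromide, C2 alcohol | OCC/C(COC(C)=O)=C/[C@H]1OC(=O)C(=C)[C@@H]1[C@@H](OC(C)=O)CC(=C)CBr | intermediate
34 | bromo aldehyde | O=CC/C(COC(C)=O)=C/[C@H]1OC(=O)C(=C)[C@@H]1[C@@H](OC(C)=O)CC(=C)CBr | intermediate
35 | allylchromium dichloride aldehyde | O=CC/C(COC(C)=O)=C/[C@H]1OC(=O)C(=C)[C@@H]1[C@@H](OC(C)=O)CC(=C)C[Cr](Cl)Cl | intermediate
36 | ten-membered C2 carbinol (C2 epimers) | C=C1CC(O)C/C(COC(C)=O)=C/[C@H]2OC(=O)C(=C)[C@@H]2[C@@H](OC(C)=O)C1 | intermediate
37 | CNP0183179.1 | C=C1CC(=O)C/C(COC(C)=O)=C/[C@H]2OC(=O)C(=C)[C@@H]2[C@@H](OC(C)=O)C1 | target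

**Step count**
- Total step count: 21.
- Longest linear sequence: 18 steps (from 4 through steps 2–5 and 8–21).

**Steps most likely to fail**

1. **Step 15.** The two catalytic cycles may interfere with each other. The boronate may protodeboronate, tert-butoxide may cleave the acetates before it is consumed, or the π-allyl complex may be captured by nucleophiles other than the carboxylate. The fallback sets out from 27 and splits the two bond formations into two isolated, individually known reactions. The copper-catalysed carboxylation alone is run on 27 (Cu(IPr)Cl, KOt-Bu, CO2, THF) and the mixture is acidified to give the free 2-substituted acrylic acid diacetate F1. In a second flask F1 is closed by palladium-catalysed intramolecular allylic acyloxylation (Pd2(dba)3, dppb, Et3N, THF). The route is rejoined at 29.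

2. **Step 20.** Protonolysis or intermolecular coupling of the allylchromium may outrun closure of the strained ten-membered ring. The fallback sets out from 34 and replaces the reductive organochromium closure with a Lewis-base-activated allylsilane addition. HSiCl3, CuCl (cat.) and i-Pr2NEt in Et2O convert the allylic bromide into the allyltrichlorosilane aldehyde F2, which is inert toward its own aldehyde in ether. Slow dilution into DMF forms the hypervalent silicate, which adds through a closed six-membered transition state. The route is rejoined at 36.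

3. **Step 8.** Enolisation during or after the addition may cause migration of either β,γ-double bond into conjugation, epimerisation at C7, or retro-aldol cleavage. The fallback sets out from 12 and avoids the ketone.
   - Et3SiOTf and 2,6-lutidine give the O6-triethylsilyl Weinreb amide F3.
   - i-Bu2AlH at −78 °C gives the C8 aldehyde F4.
   - Grignard reagent 16 and i-PrOBpin give the pinacol 2-[(tert-butyldimethylsilyloxy)methyl]allylboronate F5.
   - Allylboration of F4 with F5 is catalysed by a chiral phosphoric acid (3,3′-bis(2,4,6-triisopropylphenyl)-BINOL hydrogen phosphate, with the enantiomer chosen so that O8 ends up syn to C11). This sets C8 under catalyst control and gives the O6-silylated homoallylic alcohol F6.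
   - PPTS in MeOH removes the secondary triethylsilyl ether, and the route is rejoined at 19.

**Further compounds**
F1 | step 15 | 2-substituted acrylic acid C6,C8-diacetate | CC(C)(C)[Si](C)(C)OCC/C(CO[Si](CC)(CC)CC)=C/[C@@H](OC(C)=O)[C@H](C(=C)C(=O)O)[C@@H](OC(C)=O)CC(=C)CO[Si](C)(C)C(C)(C)C
F2 | step 20 | allyltrichlorosilane aldehyde | O=CC/C(COC(C)=O)=C/[C@H]1OC(=O)C(=C)[C@@H]1[C@@H](OC(C)=O)CC(=C)C[Si](Cl)(Cl)Cl
F3 | step 8 | O6-triethylsilyl Weinreb amide | CC(C)(C)[Si](C)(C)OCCC#C[C@@H](O[Si](CC)(CC)CC)[C@H](C(Br)=C)C(=O)N(C)OC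
F4 | step 8 | C8 aldehyde | CC(C)(C)[Si](C)(C)OCCC#C[C@@H](O[Si](CC)(CC)CC)[C@H](C(Br)=C)C=O
F5 | step 8 | pinacol 2-[(tert-butyldimethylsilyloxy)methyl]allylboronate | C=C(CB1OC(C)(C)C(C)(C)O1)CO[Si](C)(C)C(C)(C)C
F6 | step 8 | O6-silylated homoallylic alcohol | CC(C)(C)[Si](C)(C)OCCC#C[C@@H](O[Si](CC)(CC)CC)[C@H](C(Br)=C)[C@@H](O)CC(=C)CO[Si](C)(C)C(C)(C)C
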